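**Plan**

- The last disconnections remove the four MOM ethers and the C2–H bond: target ⇐ tetra-MOM (2S)-flavanone ⇐ tetra-MOM flavone.
- The flavone is cut at C4a–C4, C4–C3 and O1–C2. The C4 carbonyl carbon lies between ring A carbon C4a and C3, and O1 sits on C8a next to C4a, so ring C divides into an ortho-iodophenol, carbon monoxide (C4) and the ring B arylacetylene (C3, C2).
- Ring A: phloroglucinol is differentiated (two MOM ethers, the third oxygen first as a silyl ether and then as an oxanyl acetal). Its three C–H bonds are replaced one at a time by directed ortho-metalation: prenyl at C4, prenyl at C2, iodine at C6.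
- Ring B: 3,5-dihydroxybenzaldehyde is MOM-protected and homologated to the terminal alkyne.
- Forward order: rings A and B are carried in, ring C closes in the three-component carbonylative annulation, and the single stereocentre (C2, S) is then set by ligand-controlled copper hydride 1,4-reduction and kept through an acidic, non-enolising deprotection.

Key step: step 11

Remark: the oxanyl acetal carbon makes compounds 8 to 12 racemic; this centre is removed in step 8 and has no bearing on the target.
Assumption: (S)-DTBM-SEGPHOS is taken to direct hydride to the C2 face that gives the (2S) product; if a model flavone shows the opposite sense, the (R)-ligand is used with no other change.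

**Route**

Step 1
Reactants: 1 phloroglucinol
Product: 2 3,5-bis(methoxymethoxy)phenol
Conditions: MOMCl (2.1 equiv), i-Pr2NEt (2.5 equiv), DMF, 0 °C → rt
Reagents that add atoms: chloromethyl methyl ether, COCCl
Why: Base-mediated O-alkylation (Williamson-type etherification with an α-chloro ether) of the symmetric triphenol with two equivalents of MOMCl should give a statistical mixture from which the bis-ether 2 is separated by chromatography, the mono-ether being resubmitted.

Step 2
Reactants: 2 3,5-bis(methoxymethoxy)phenol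
Product: 3 [3,5-bis(methoxymethoxy)phenoxy]tri(propan-2-yl)silane
Conditions: TIPSCl, imidazole, DMF, rt
Reagents that add atoms: chlorotri(propan-2-yl)silane, CC(C)[Si](Cl)(C(C)C)C(C)C
Why: Imidazole-promoted silylation of the one free phenol installs a bulky, non-coordinating TIPS ether that shields C2 and C6 and has no directing effect, so that the next metalation can only take place between the two MOM ethers.

Step 3
Reactants: 3 [3,5-bis(methoxymethoxy)phenoxy]tri(propan-2-yl)silane; 4 prenyl bromide (1-bromo-3-methylbut-2-ene)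
Product: 6 [3,5-bis(methoxymethoxy)-4-(3-methylbut-2-en-1-yl)phenoxy]tri(propan-2-yl)silane, via aryllithium 5 (not isolated)
Conditions: n-BuLi, THF, 0 °C; then CuBr·SMe2 (10 mol %), 4, −78 °C → rt
Reagents that add atoms: none
Why: Directed ortho-metalation, in which the two MOM ethers jointly guide n-BuLi to C4 (the only position both flank), followed by allylation of aryllithium 5 at the primary carbon of prenyl bromide under CuBr·SMe2 catalysis (SN2 over SN2′).

Step 4
Reactants: 6 [3,5-bis(methoxymethoxy)-4-(3-methylbut-2-en-1-yl)phenoxy]tri(propan-2-yl)silane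
Product: 7 3,5-bis(methoxymethoxy)-4-(3-methylbut-2-en-1-yl)phenol
Conditions: TBAF, THF, 0 °C; aqueous work-up
Reagents that add atoms: none
Why: Fluoride-induced Si–O cleavage, driven by the strong Si–F bond, should free the phenol while the MOM ethers and the alkene are inert to TBAF.

Step 5
Reactants: 7 3,5-bis(methoxymethoxy)-4-(3-methylbut-2-en-1-yl)phenol
Product: 8 2-[3,5-bis(methoxymethoxy)-4-(3-methylbut-2-en-1-yl)phenoxy]oxane (racemic)
Conditions: 3,4-dihydro-2H-pyran, PPTS (10 mol %), CH2Cl2, rt
Reagents that add atoms: 3,4-dihydro-2H-pyran, C1=COCCC1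
Why: Acid-catalysed addition of the phenol to the enol ether (tetrahydropyranylation) gives an aryl acetal that both directs metalation and is cleaved under far milder acid than an aryl MOM ether.

Step 6
Reactants: 8 2-[3,5-bis(methoxymethoxy)-4-(3-methylbut-2-en-1-yl)phenoxy]oxane; 4 prenyl bromide
Product: 10 2-[3,5-bis(methoxymethoxy)-2,4-bis(3-methylbut-2-en-1-yl)phenoxy]oxane (racemic), via aryllithium 9 (not isolated)
Conditions: n-BuLi, THF, 0 °C; then CuBr·SMe2 (10 mol %), 4, −78 °C → rt
Reagents that add atoms: none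
Why: Directed ortho-metalation at C2, which is flanked by the oxanyl acetal and a MOM ether and is equivalent to C6 so that only one regioisomer can form, followed by copper-catalysed SN2 allylation of aryllithium 9 with prenyl bromide.

Step 7
Reactants: 10 2-[3,5-bis(methoxymethoxy)-2,4-bis(3-methylbut-2-en-1-yl)phenoxy]oxane
Product: 12 2-[2-iodo-3,5-bis(methoxymethoxy)-4,6-bis(3-methylbut-2-en-1-yl)phenoxy]oxane (racemic), via aryllithium 11 (not isolated)
Conditions: n-BuLi, THF, 0 °C; then I2, THF, −78 °C; aq. Na2S2O3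
Reagents that add atoms: iodine, II
Why: Directed ortho-metalation at the last ring C–H (between the oxanyl acetal and a MOM ether) and iodinolysis of aryllithium 11 at −78 °C place iodine without electrophilic aromatic iodination, so that iodoetherification of the prenyl groups is avoided.

Step 8
Reactants: 12 2-[2-iodo-3,5-bis(methoxymethoxy)-4,6-bis(3-methylbut-2-en-1-yl)phenoxy]oxane
Product: 13 2-iodo-3,5-bis(methoxymethoxy)-4,6-bis(3-methylbut-2-en-1-yl)phenol
Conditions: PPTS (20 mol %), MeOH, rt
Reagents that add atoms: none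
Why: Pyridinium-catalysed transacetalisation with methanol should cleave the aryl oxanyl acetal much faster than the aryl MOM ethers, and the weak acid should neither protonate the prenyl alkenes nor cause protodeiodination of the electron-rich ring.

Step 9
Reactants: 14 3,5-dihydroxybenzaldehyde
Product: 15 3,5-bis(methoxymethoxy)benzaldehyde
Conditions: MOMCl (2.5 equiv), i-Pr2NEt (3 equiv), CH2Cl2, 0 °C → rt
Reagents that add atoms: chloromethyl methyl ether, COCCl
Why: Base-mediated O-alkylation of both phenols (Williamson-type etherification) masks them in the same form as on ring A, so that one acid treatment frees all four at the end.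

Step 10
Reactants: 15 3,5-bis(methoxymethoxy)benzaldehyde
Product: 16 1-ethynyl-3,5-bis(methoxymethoxy)benzene
Conditions: dimethyl (1-diazo-2-oxopropyl)phosphonate, K2CO3, MeOH, rt
Reagents that add atoms: dimethyl (1-diazo-2-oxopropyl)phosphonate, CC(=O)C(=[N+]=[N-])P(=O)(OC)OC
Why: Seyferth–Gilbert homologation in its Ohira–Bestmann form converts the non-enolisable aldehyde into the terminal alkyne with one added carbon under K2CO3/MeOH, conditions that leave the MOM ethers intact.

Step 11
Reactants: 13 2-iodo-3,5-bis(methoxymethoxy)-4,6-bis(3-methylbut-2-en-1-yl)phenol; 16 1-ethynyl-3,5-bis(methoxymethoxy)benzene; 17 carbon monoxide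
Product: 20 2-[3,5-bis(methoxymethoxy)phenyl]-5,7-bis(methoxymethoxy)-6,8-bis(3-methylbut-2-en-1-yl)-4H-chromen-4-one, via ortho-hydroxyaryl ynone 18 (not isolated), via diethylamino enone 19 (not isolated)
Conditions: PdCl2(PPh3)2 (5 mol %), CO (20 bar), Et2NH, 100–120 °C, autoclave
Reagents that add atoms: none
Why: Zerovalent palladium, formed in situ from PdCl2(PPh3)2, should insert into the C–I bond of 13, CO then inserts to give the aroylpalladium iodide, and amine-assisted coupling with the terminal alkyne 16 releases the ortho-hydroxyaryl ynone 18, which makes C4a–C4 and C4–C3. Diethylamine adds to the ynone to give the enaminone 19, and the phenolic oxygen displaces the amine at C2 by addition–elimination, which forms O1–C2 and closes ring C in a 6-endo mode (6-endo-trig on the enaminone, formally 6-endo-dig on the ynone). The closest known reaction type is the palladium-catalysed carbonylative coupling and cyclisation of ortho-iodophenols with terminal acetylenes in secondary amines, which gives flavones. No stereocentre is formed. The step needs carbonylative over direct alkynylation, which the CO pressure, the absence of a copper co-catalyst and the electron-rich aryl group (fast acyl formation) should secure, and six- over five-membered (aurone) closure, which the secondary amine secures by turning the ynone into the enaminone before the oxygen attacks. The C–I bond is the only site open to oxidative addition on the fully substituted ring A, and the trisubstituted prenyl alkenes lie meta to the reacting carbon, out of reach of the acylpalladium centre.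

Step 12
Reactants: 20 2-[3,5-bis(methoxymethoxy)phenyl]-5,7-bis(methoxymethoxy)-6,8-bis(3-methylbut-2-en-1-yl)-4H-chromen-4-one
Product: 22 (2S)-2-[3,5-bis(methoxymethoxy)phenyl]-5,7-bis(methoxymethoxy)-6,8-bis(3-methylbut-2-en-1-yl)-2,3-dihydro-4H-chromen-4-one, via silyl enol ether 21 (not isolated)
Conditions: Cu(OAc)2 (5 mol %), (S)-DTBM-SEGPHOS (5.5 mol %), (EtO)2MeSiH (3 equiv), toluene, 0 °C → rt; then 1 M aq. HCl, THF, 0 °C, brief
Reagents that add atoms: none
Why: Asymmetric copper hydride conjugate reduction, in which the bisphosphine-ligated CuH should add hydride to C2 of the chromone enone from the face chosen by the C2-symmetric ligand and so set (2S), the product being held as silyl enol ether 21 (shielded from 1,2-reduction and from ring opening) until mild acidic hydrolysis, while the isolated trisubstituted alkenes are inert to CuH.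

Step 13
Reactants: 22 (2S)-2-[3,5-bis(methoxymethoxy)phenyl]-5,7-bis(methoxymethoxy)-6,8-bis(3-methylbut-2-en-1-yl)-2,3-dihydro-4H-chromen-4-one
Product: 23 (2S)-2-(3,5-dihydroxyphenyl)-5,7-dihydroxy-6,8-bis(3-methylbut-2-en-1-yl)-2,3-dihydro-4H-chromen-4-one (CID26213315)
Conditions: 3 M aq. HCl, MeOH, 50 °C
Reagents that add atoms: none
Why: Acid-catalysed acetal methanolysis should remove the four aryl MOM ethers, a deprotection established for prenylated flavanones, and the C2 stereocentre is kept because flavanones racemise through base-induced ring opening and not under dilute acid at moderate temperature.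

**Compound list**

1 | phloroglucinol (benzene-1,3,5-triol) | Oc1cc(O)cc(O)c1 | starting material
2 | 3,5-bis(methoxymethoxy)phenol | Oc1cc(OCOC)cc(OCOC)c1 | intermediate
3 | [3,5-bis(methoxymethoxy)phenoxy]tri(propan-2-yl)silane | CC(C)[Si](Oc1cc(OCOC)cc(OCOC)c1)(C(C)C)C(C)C | intermediate
4 | prenyl bromide (1-bromo-3-methylbut-2-ene) | CC(C)=CCBr | starting material
5 | [2,6-bis(methoxymethoxy)-4-(triisopropylsilyloxy)phenyl]lithium | [Li]c1c(OCOC)cc(O[Si](C(C)C)(C(C)C)C(C)C)cc1OCOC | intermediate (not isolated)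
6 | [3,5-bis(methoxymethoxy)-4-(3-methylbut-2-en-1-yl)phenoxy]tri(propan-2-yl)silane | CC(C)=CCc1c(OCOC)cc(O[Si](C(C)C)(C(C)C)C(C)C)cc1OCOC | intermediate
7 | 3,5-bis(methoxymethoxy)-4-(3-methylbut-2-en-1-yl)phenol | CC(C)=CCc1c(OCOC)cc(O)cc1OCOC | intermediate
8 | 2-[3,5-bis(methoxymethoxy)-4-(3-methylbut-2-en-1-yl)phenoxy]oxane, racemic | CC(C)=CCc1c(OCOC)cc(OC2CCCCO2)cc1OCOC | intermediate
9 | [2,4-bis(methoxymethoxy)-3-(3-methylbut-2-en-1-yl)-6-(oxan-2-yloxy)phenyl]lithium, racemic | [Li]c1c(OC2CCCCO2)cc(OCOC)c(CC=C(C)C)c1OCOC | intermediate (not isolated)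
10 | 2-[3,5-bis(methoxymethoxy)-2,4-bis(3-methylbut-2-en-1-yl)phenoxy]oxane, racemic | CC(C)=CCc1c(OC2CCCCO2)cc(OCOC)c(CC=C(C)C)c1OCOC | intermediate
11 | [2,4-bis(methoxymethoxy)-3,5-bis(3-methylbut-2-en-1-yl)-6-(oxan-2-yloxy)phenyl]lithium, racemic | [Li]c1c(OCOC)c(CC=C(C)C)c(OCOC)c(CC=C(C)C)c1OC1CCCCO1 | intermediate (not isolated)
12 | 2-[2-iodo-3,5-bis(methoxymethoxy)-4,6-bis(3-methylbut-2-en-1-yl)phenoxy]oxane, racemic | Ic1c(OCOC)c(CC=C(C)C)c(OCOC)c(CC=C(C)C)c1OC1CCCCO1 | intermediate
13 | 2-iodo-3,5-bis(methoxymethoxy)-4,6-bis(3-methylbut-2-en-1-yl)phenol | Oc1c(CC=C(C)C)c(OCOC)c(CC=C(C)C)c(OCOC)c1I | intermediate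
14 | 3,5-dihydroxybenzaldehyde | O=Cc1cc(O)cc(O)c1 | starting material
15 | 3,5-bis(methoxymethoxy)benzaldehyde | O=Cc1cc(OCOC)cc(OCOC)c1 | intermediate
16 | 1-ethynyl-3,5-bis(methoxymethoxy)benzene | C#Cc1cc(OCOC)cc(OCOC)c1 | intermediate
17 | carbon monoxide | [C-]#[O+] | starting material
18 | 3-[3,5-bis(methoxymethoxy)phenyl]-1-[2-hydroxy-4,6-bis(methoxymethoxy)-3,5-bis(3-methylbut-2-en-1-yl)phenyl]prop-2-yn-1-one | O=C(C#Cc1cc(OCOC)cc(OCOC)c1)c1c(O)c(CC=C(C)C)c(OCOC)c(CC=C(C)C)c1OCOC | intermediate (not isolated)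
19 | (E)-3-(diethylamino)-3-[3,5-bis(methoxymethoxy)phenyl]-1-[2-hydroxy-4,6-bis(methoxymethoxy)-3,5-bis(3-methylbut-2-en-1-yl)phenyl]prop-2-en-1-one (drawn E; the geometry is lost on cyclisation) | CCN(CC)/C(=C/C(=O)c1c(O)c(CC=C(C)C)c(OCOC)c(CC=C(C)C)c1OCOC)c1cc(OCOC)cc(OCOC)c1 | intermediate (not isolated)
20 | 2-[3,5-bis(methoxymethoxy)phenyl]-5,7-bis(methoxymethoxy)-6,8-bis(3-methylbut-2-en-1-yl)-4H-chromen-4-one | CC(C)=CCc1c(OCOC)c(CC=C(C)C)c2c(c1OCOC)C(=O)C=C(c1cc(OCOC)cc(OCOC)c1)O2 | intermediate
21 | {[(2S)-2-[3,5-bis(methoxymethoxy)phenyl]-5,7-bis(methoxymethoxy)-6,8-bis(3-methylbut-2-en-1-yl)-2H-chromen-4-yl]oxy}diethoxy(methyl)silane | CC(C)=CCc1c(OCOC)c(CC=C(C)C)c2c(c1OCOC)C(O[Si](C)(OCC)OCC)=C[C@@H](c1cc(OCOC)cc(OCOC)c1)O2 | intermediate (not isolated)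
22 | (2S)-2-[3,5-bis(methoxymethoxy)phenyl]-5,7-bis(methoxymethoxy)-6,8-bis(3-methylbut-2-en-1-yl)-2,3-dihydro-4H-chromen-4-one | CC(C)=CCc1c(OCOC)c(CC=C(C)C)c2c(c1OCOC)C(=O)C[C@@H](c1cc(OCOC)cc(OCOC)c1)O2 | intermediate
23 | (2S)-2-(3,5-dihydroxyphenyl)-5,7-dihydroxy-6,8-bis(3-methylbut-2-en-1-yl)-2,3-dihydro-4H-chromen-4-one | CC(C)=CCc1c(O)c(CC=C(C)C)c2c(c1O)C(=O)C[C@@H](c1cc(O)cc(O)c1)O2 | target

**Count and risks**

Total step count: 13. Longest linear sequence: 11 steps (steps 1 to 8, then 11 to 13); steps 9 and 10 form the two-step side branch to the alkyne.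

The three steps most likely to fail:

Step 11. Oxidative addition into the doubly ortho-substituted, electron-rich C–I bond may be slow, so that alkyne oligomerisation, direct alkynylation without CO uptake (leading on to a benzofuran) or five-membered aurone closure could compete with the carbonylative 6-endo annulation. Fallback, setting out from 10 and returning at 20: 10 is lithiated as in step 7 to give 11, which is quenched with DMF to give 4,6-bis(methoxymethoxy)-3,5-bis(3-methylbut-2-en-1-yl)-2-(oxan-2-yloxy)benzaldehyde F1. Alkyne 16 is deprotonated with n-BuLi in THF at −78 °C to {[3,5-bis(methoxymethoxy)phenyl]ethynyl}lithium F2, which adds to F1 to give the propargylic alcohol 3-[3,5-bis(methoxymethoxy)phenyl]-1-[4,6-bis(methoxymethoxy)-3,5-bis(3-methylbut-2-en-1-yl)-2-(oxan-2-yloxy)phenyl]prop-2-yn-1-ol F3. Oxidation with MnO2 in CH2Cl2 gives the oxanyl-protected ynone 3-[3,5-bis(methoxymethoxy)phenyl]-1-[4,6-bis(methoxymethoxy)-3,5-bis(3-methylbut-2-en-1-yl)-2-(oxan-2-yloxy)phenyl]prop-2-yn-1-one F4. PPTS in MeOH then frees the phenol to give ynone 18, which on warming with Et2NH in EtOH should pass through enaminone 19 to flavone 20. In this detour C4 comes from DMF and no palladium or CO is needed.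

Step 12. Hydride transfer to C2 of an electron-rich vinylogous ester may be sluggish or poorly face-selective, and β-elimination of the ring oxygen from the enolate could erode the enantiomeric purity. Fallback, setting out from 20 and returning at 22: 1,4-reduction of 20 with LiBH(s-Bu)3 in THF at −78 °C gives racemic 2-[3,5-bis(methoxymethoxy)phenyl]-5,7-bis(methoxymethoxy)-6,8-bis(3-methylbut-2-en-1-yl)-2,3-dihydro-4H-chromen-4-one F5. Kinetic resolution by asymmetric transfer hydrogenation with RuCl(p-cymene)[(R,R)-TsDPEN] and HCO2H/Et3N, run to about half conversion, should reduce the (2R) ketone faster to the 2,4-cis alcohol (2R,4R)-2-[3,5-bis(methoxymethoxy)phenyl]-5,7-bis(methoxymethoxy)-6,8-bis(3-methylbut-2-en-1-yl)-3,4-dihydro-2H-chromen-4-ol F6 and leave the (2S) ketone 22, which is separated by chromatography.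

Step 6. Deprotonation at the benzylic and allylic CH2 of the C4 prenyl group (lateral metalation) may compete with ring metalation, and SN2′ attack on prenyl bromide may give the branched isomer. Fallback, setting out from 7 and returning at 10: Tsuji–Trost O-allylation of phenol 7 with tert-butyl 2-methylbut-3-en-2-yl carbonate and Pd(PPh3)4 in THF at 0 °C gives the tertiary allyl ether 1,3-bis(methoxymethoxy)-5-[(2-methylbut-3-en-2-yl)oxy]-2-(3-methylbut-2-en-1-yl)benzene F7. Aromatic Claisen rearrangement in toluene at 110 °C moves the allyl unit to the free ortho position with allylic inversion and gives 3,5-bis(methoxymethoxy)-2,4-bis(3-methylbut-2-en-1-yl)phenol F8. Tetrahydropyranylation as in step 5 then gives 10.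

**Further compounds**

F1 | step 11 | 4,6-bis(methoxymethoxy)-3,5-bis(3-methylbut-2-en-1-yl)-2-(oxan-2-yloxy)benzaldehyde, racemic | O=Cc1c(OCOC)c(CC=C(C)C)c(OCOC)c(CC=C(C)C)c1OC1CCCCO1
F2 | step 11 | {[3,5-bis(methoxymethoxy)phenyl]ethynyl}lithium | [Li]C#Cc1cc(OCOC)cc(OCOC)c1
F3 | step 11 | 3-[3,5-bis(methoxymethoxy)phenyl]-1-[4,6-bis(methoxymethoxy)-3,5-bis(3-methylbut-2-en-1-yl)-2-(oxan-2-yloxy)phenyl]prop-2-yn-1-ol, mixture of diastereomers | OC(C#Cc1cc(OCOC)cc(OCOC)c1)c1c(OCOC)c(CC=C(C)C)c(OCOC)c(CC=C(C)C)c1OC1CCCCO1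
F4 | step 11 | 3-[3,5-bis(methoxymethoxy)phenyl]-1-[4,6-bis(methoxymethoxy)-3,5-bis(3-methylbut-2-en-1-yl)-2-(oxan-2-yloxy)phenyl]prop-2-yn-1-one, racemic | O=C(C#Cc1cc(OCOC)cc(OCOC)c1)c1c(OCOC)c(CC=C(C)C)c(OCOC)c(CC=C(C)C)c1OC1CCCCO1
F5 | step 12 | 2-[3,5-bis(methoxymethoxy)phenyl]-5,7-bis(methoxymethoxy)-6,8-bis(3-methylbut-2-en-1-yl)-2,3-dihydro-4H-chromen-4-one, racemic | CC(C)=CCc1c(OCOC)c(CC=C(C)C)c2c(c1OCOC)C(=O)CC(c1cc(OCOC)cc(OCOC)c1)O2
F6 | step 12 | (2R,4R)-2-[3,5-bis(methoxymethoxy)phenyl]-5,7-bis(methoxymethoxy)-6,8-bis(3-methylbut-2-en-1-yl)-3,4-dihydro-2H-chromen-4-ol | CC(C)=CCc1c(OCOC)c(CC=C(C)C)c2c(c1OCOC)[C@H](O)C[C@H](c1cc(OCOC)cc(OCOC)c1)O2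
F7 | step 6 | 1,3-bis(methoxymethoxy)-5-[(2-methylbut-3-en-2-yl)oxy]-2-(3-methylbut-2-en-1-yl)benzene | C=CC(C)(C)Oc1cc(OCOC)c(CC=C(C)C)c(OCOC)c1
F8 | step 6 | 3,5-bis(methoxymethoxy)-2,4-bis(3-methylbut-2-en-1-yl)phenol | Oc1cc(OCOC)c(CC=C(C)C)c(OCOC)c1CC=C(C)C
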